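**Retrosynthetic overview**
- The 7β‑OH is set last by reduction of a C7 ketone; the (12Z)‑diene is unveiled just before that by vinylation of a (Z)‑alkenyl chloride carried through the whole route.
- 6α‑OAc comes from Rubottom oxidation and acetylation of an 8α‑hydroxy‑7‑ketone, which comes from α‑face dihydroxylation and oxidation of a Δ7 alkene.
- Rings A and B (C5, C9, C10) are formed together, A then B, in one chiral Brønsted‑acid (IDPi) proton‑initiated bicyclisation of an achiral tetraene that ends by proton loss.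
- The tetraene is assembled from (E)‑geranylacetone, Me3Al and (Z)‑1,3‑dichlorobut‑2‑ene (alkyne formation, carboalumination, Pd allylation).

Assumption: labdane numbering with α/β descriptors is used for the bicyclic compounds (normal series: 5α‑H, 9α‑H, 10β‑Me), and (E)‑geranylacetone and (Z)‑1,3‑dichlorobut‑2‑ene are bought as single isomers (the latter distilled from the commercial E/Z mixture if needed).

**Step 1**
Reactants: 1 (E)-geranylacetone
Product: 3 (5E)-6,10-dimethylundeca-5,9-dien-1-yne, via enol phosphate 2 (not isolated)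
Conditions: LDA (1.05 equiv), THF, −78 °C; ClP(O)(OEt)2, −78 °C → rt; LDA (2.3 equiv), −78 °C → rt; aq. NH4Cl
Reagents that add atoms: diethyl chlorophosphate CCOP(=O)(Cl)OCC (its atoms are in 2 only)
Why: The kinetic methyl-side enolate is O-phosphorylated and the terminal enol phosphate undergoes LDA-induced elimination to the terminal alkyne (Negishi methyl ketone → alkyne protocol), leaving the trisubstituted alkenes untouched and creating no stereocentre.

**Step 2**
Reactants: 3 (5E)-6,10-dimethylundeca-5,9-dien-1-yne; 4 (Z)-1,3-dichlorobut-2-ene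
Product: 6 (2Z,5E,9E)-2-chloro-6,10,14-trimethylpentadeca-2,5,9,13-tetraene, via alkenylalane 5 (not isolated)
Conditions: Me3Al (2 equiv), Cp2ZrCl2 (20 mol%), ClCH2CH2Cl, rt; then 4, Pd(PPh3)4 (5 mol%), THF, rt
Reagents that add atoms: trimethylaluminium C[Al](C)C
Why: Zr-catalysed syn-methylalumination (Negishi carboalumination) gives the (E)-alkenylalane, which Pd(0) couples at the CH2 terminus of the allylic chloride of 4 (alkenyl–allyl cross-coupling) with retention of both alkene geometries, the vinylic C–Cl being inert to Pd/PPh3.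

**Step 3**
Reactants: 6 (2Z,5E,9E)-2-chloro-6,10,14-trimethylpentadeca-2,5,9,13-tetraene
Product: 7 (12Z)-13-chloro-14,15-dinorlabda-7,12-diene (trans-decalin, 5α-H, 10β-Me, 9β side chain)
Conditions: chiral IDPi Brønsted acid (3 mol%; the enantiomer that converts (3E,7E)-homofarnesol into (−)-ambrox), (CF3)3COH/CH2Cl2, −40 °C
Reagents that add atoms: none
Why: Proposed new method: the confined imidodiphosphorimidate acid protonates the terminal trisubstituted alkene of the chair–chair-folded all-E polyene inside its chiral pocket, anti additions across the 5E and 9E alkenes form C4–C5 and C9–C10 and fix 5α-H, 10β-Me and the 9β side chain relative to one another (Stork–Eschenmoser) while the chiral counter-anion fixes the absolute sense, and because the chloroalkenyl tail cannot trap the C8 cation (it would need a 4- or 5-endo closure and its C=C is deactivated by Cl) the ion pair collapses by loss of the axial 7α-H to the anion, giving the Δ7 alkene and regenerating the acid; the closest known reaction type is the IDPi-catalysed OH- or CO2H-terminated polyene cyclisation (homofarnesol → ambrox), together with superacid cyclisations of farnesyl derivatives that end by proton loss to drim-7-enes.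

**Step 4**
Reactants: 7 (12Z)-13-chloro-14,15-dinorlabda-7,12-diene
Product: 8 (12Z)-13-chloro-14,15-dinorlabd-12-ene-7α,8α-diol
Conditions: OsO4 (5 mol%), NMO (2 equiv), acetone/t-BuOH/H2O, rt
Reagents that add atoms: osmium tetroxide O=[Os](=O)(=O)=O; N-methylmorpholine N-oxide C[N+]1([O-])CCOCC1; water O
Why: Upjohn syn-dihydroxylation takes the electron-rich ring alkene (the chloroalkene is deactivated) from the α face opposite the axial C10 methyl, setting 7α-OH and 8α-OH with 8β-Me.

**Step 5**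
Reactants: 8 (12Z)-13-chloro-14,15-dinorlabd-12-ene-7α,8α-diol
Product: 9 (12Z)-13-chloro-8α-hydroxy-14,15-dinorlabd-12-en-7-one
Conditions: Dess–Martin periodinane (1.3 equiv), pyridine, CH2Cl2, 0 °C → rt
Reagents that add atoms: none
Why: Dess–Martin oxidation converts only the secondary 7-OH (the tertiary 8-OH cannot be oxidised), so the C8 stereocentre is kept in the α-ketol.

**Step 6**
Reactants: 9 (12Z)-13-chloro-8α-hydroxy-14,15-dinorlabd-12-en-7-one
Product: 12 (12Z)-13-chloro-6α,8α-dihydroxy-14,15-dinorlabd-12-en-7-one, via bis-silyl enol ether 10 (not isolated), via bis-silyloxy ketone 11 (not isolated)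
Conditions: TMSOTf (3 equiv), Et3N (4 equiv), CH2Cl2, 0 °C → rt; mCPBA (1.1 equiv), hexane/CH2Cl2, −20 °C; 1 M HCl, THF, 0 °C
Reagents that add atoms: mCPBA O=C(OO)c1cccc(Cl)c1; trimethylsilyl triflate C[Si](C)(C)OS(=O)(=O)C(F)(F)F (its atoms are in 10 and 11 only)
Why: Rubottom oxidation: the ketone can enolise only toward C6 (C8 is quaternary), and the Δ6 silyl enol ether is epoxidised on the α face because the β face is blocked by the axial C10 and C4β methyls, so silyl migration gives the equatorial 6α-oxygen.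

**Step 7**
Reactants: 12 (12Z)-13-chloro-6α,8α-dihydroxy-14,15-dinorlabd-12-en-7-one
Product: 13 (12Z)-6α-acetoxy-13-chloro-8α-hydroxy-14,15-dinorlabd-12-en-7-one
Conditions: Ac2O (1.5 equiv), pyridine, DMAP (10 mol%), CH2Cl2, 0 °C → rt
Reagents that add atoms: acetic anhydride CC(=O)OC(C)=O
Why: DMAP-catalysed acylation takes the only secondary hydroxyl (the tertiary 8-OH is inert here), so the acetate is fixed on O6 before a 7-OH exists.

**Step 8**
Reactants: 13 (12Z)-6α-acetoxy-13-chloro-8α-hydroxy-14,15-dinorlabd-12-en-7-one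
Product: 14 (12Z)-6α-acetoxy-8α-hydroxylabda-12,14-dien-7-one
Conditions: CH2=CHZnBr (3 equiv), XPhos Pd G3 (5 mol%), THF, 50 °C
Reagents that add atoms: vinylzinc bromide C=C[Zn]Br
Why: Negishi coupling of the alkenyl chloride proceeds with retention through oxidative addition, transmetalation and reductive elimination, giving the (12Z)-diene, and the organozinc tolerates the ketone, the acetate and the tertiary alcohol.

**Step 9**
Reactants: 14 (12Z)-6α-acetoxy-8α-hydroxylabda-12,14-dien-7-one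
Product: 15 (12Z)-6α-acetoxylabda-12,14-diene-7β,8α-diol (5S,6R,7S,8S,9R,10S; CNP0138393.1)
Conditions: NaBH4 (1.5 equiv), CeCl3·7H2O (1.5 equiv), MeOH/THF, −78 °C; AcOH quench at −78 °C
Reagents that add atoms: none
Why: Luche reduction: the small hydride attacks C7 axially from the α face (anti to the axial 8β-methyl), giving the equatorial 7β-OH, while the low temperature and acidic quench suppress 6→7 acetyl migration and the diene is inert.

**Compound list**
1 | (E)-geranylacetone, (5E)-6,10-dimethylundeca-5,9-dien-2-one | CC(=O)CC/C=C(\C)CCC=C(C)C | starting material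
2 | diethyl (5E)-6,10-dimethylundeca-1,5,9-trien-2-yl phosphate | C=C(OP(=O)(OCC)OCC)CC/C=C(\C)CCC=C(C)C | intermediate
3 | (5E)-6,10-dimethylundeca-5,9-dien-1-yne | C#CCC/C=C(\C)CCC=C(C)C | intermediate
4 | (Z)-1,3-dichlorobut-2-ene | ClC/C=C(/C)Cl | starting material
5 | dimethyl[(1E,5E)-2,6,10-trimethylundeca-1,5,9-trien-1-yl]alane | C[Al](C)/C=C(\C)CC/C=C(\C)CCC=C(C)C | intermediate
6 | (2Z,5E,9E)-2-chloro-6,10,14-trimethylpentadeca-2,5,9,13-tetraene | C/C(Cl)=C/C/C=C(\C)CC/C=C(\C)CCC=C(C)C | intermediate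
7 | (12Z)-13-chloro-14,15-dinorlabda-7,12-diene | Cl/C(C)=C\C[C@H]1C(C)=CC[C@H]2C(C)(C)CCC[C@@]21C | intermediate
8 | (12Z)-13-chloro-14,15-dinorlabd-12-ene-7α,8α-diol | Cl/C(C)=C\C[C@H]1[C@](C)(O)[C@H](O)C[C@H]2C(C)(C)CCC[C@@]21C | intermediate
9 | (12Z)-13-chloro-8α-hydroxy-14,15-dinorlabd-12-en-7-one | Cl/C(C)=C\C[C@H]1[C@](C)(O)C(=O)C[C@H]2C(C)(C)CCC[C@@]21C | intermediate
10 | (12Z)-13-chloro-7,8α-bis(trimethylsilyloxy)-14,15-dinorlabda-6,12-diene | Cl/C(C)=C\C[C@H]1[C@](C)(O[Si](C)(C)C)C(O[Si](C)(C)C)=C[C@H]2C(C)(C)CCC[C@@]21C | intermediate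
11 | (12Z)-13-chloro-6α,8α-bis(trimethylsilyloxy)-14,15-dinorlabd-12-en-7-one | Cl/C(C)=C\C[C@H]1[C@](C)(O[Si](C)(C)C)C(=O)[C@H](O[Si](C)(C)C)[C@H]2C(C)(C)CCC[C@@]21C | intermediate
12 | (12Z)-13-chloro-6α,8α-dihydroxy-14,15-dinorlabd-12-en-7-one | Cl/C(C)=C\C[C@H]1[C@](C)(O)C(=O)[C@H](O)[C@H]2C(C)(C)CCC[C@@]21C | intermediate
13 | (12Z)-6α-acetoxy-13-chloro-8α-hydroxy-14,15-dinorlabd-12-en-7-one | Cl/C(C)=C\C[C@H]1[C@](C)(O)C(=O)[C@H](OC(C)=O)[C@H]2C(C)(C)CCC[C@@]21C | intermediate
14 | (12Z)-6α-acetoxy-8α-hydroxylabda-12,14-dien-7-one | C=C/C(C)=C\C[C@H]1[C@](C)(O)C(=O)[C@H](OC(C)=O)[C@H]2C(C)(C)CCC[C@@]21C | intermediate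
15 | (12Z)-6α-acetoxylabda-12,14-diene-7β,8α-diol (5S,6R,7S,8S,9R,10S) | C=C/C(C)=C\C[C@H]1[C@](C)(O)[C@@H](O)[C@H](OC(C)=O)[C@H]2C(C)(C)CCC[C@@]21C | target

**Totals**
Total step count: 9. Longest linear sequence: 9 steps (from 1).

**Three steps most likely to fail**

Step 3 (the proposed new step). The risks are proton loss toward C17 or C9 instead of C7 (Δ8(17) or Δ8(9) isomers), lower enantioinduction without a hydrogen-bonding anchor, and protonation of the chloroalkene. The diol 8 should allow the ee to be raised by crystallisation. The fallback uses known chemistry; it sets out from alkenylalane 5 and comes back at 7. Alkenylalane 5 is turned into its ate complex with n-BuLi and opened with ethylene oxide to (3E,7E)-homofarnesol F1. The known IDPi-catalysed OH-terminated cyclisation of this alcohol gives (−)-ambrox F2. RuCl3/NaIO4 oxidises the only ether CH2 to give (+)-sclareolide F3, and DIBAL at −78 °C gives sclareolide lactol F4. CrCl2/CH3CCl3 (Z)-selective chloro-olefination of the open hydroxy-aldehyde form gives (12Z)-13-chloro-14,15-dinorlabd-12-en-8α-ol F5. Dehydration (SOCl2/pyridine or Burgess reagent) then gives 7 together with its Δ8(17) isomer, which is removed on AgNO3–silica; this last step is unselective and is the weak point of the fallback.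

Step 6. The risks are slow enolisation at the hindered C6 and side reactions of the α-ketol (acyloin shift, enediol isomerisation). The fallback sets C6 and C7 together by hydroboration and so also replaces step 9; it sets out from 9 and comes back at 15. TESOTf/Et3N converts 9 into (12Z)-13-chloro-7,8α-bis(triethylsilyloxy)-14,15-dinorlabda-6,12-diene F6. BH3·THF adds syn from the α face (boron at C6), and NaBO3 oxidation gives (12Z)-13-chloro-7β,8α-bis(triethylsilyloxy)-14,15-dinorlabd-12-en-6α-ol F7, already with the trans-diequatorial 6α,7β pattern. Ac2O/DMAP gives (12Z)-13-chloro-7β,8α-bis(triethylsilyloxy)-14,15-dinorlabd-12-en-6α-yl acetate F8. Negishi vinylation as in step 8 gives (12Z)-7β,8α-bis(triethylsilyloxy)labda-12,14-dien-6α-yl acetate F9, and HF·pyridine removes both silyl groups to give 15.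

Step 8. The risk is that the unactivated trisubstituted alkenyl chloride resists oxidative addition under conditions mild enough for the α-acetoxy ketone. The fallback moves the C–C coupling to the robust diol stage; it sets out from 8 and comes back at 14. Kumada coupling of 8 (vinylMgBr in excess, NiCl2(dppp), THF) gives (12Z)-labda-12,14-diene-7α,8α-diol F10. Dess–Martin oxidation gives (12Z)-8α-hydroxylabda-12,14-dien-7-one F11. TMSOTf/Et3N gives (12Z)-7,8α-bis(trimethylsilyloxy)labda-6,12,14-triene F12. DMDO (1.0 equiv, −78 °C; the silyl enol ether reacts far faster than the diene) gives (12Z)-6α,8α-bis(trimethylsilyloxy)labda-12,14-dien-7-one F13. Dilute acid gives (12Z)-6α,8α-dihydroxylabda-12,14-dien-7-one F14, which is acetylated as in step 7 to 14.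

**Further compounds**
F1 | step 3 | (3E,7E)-homofarnesol, (3E,7E)-4,8,12-trimethyltrideca-3,7,11-trien-1-ol | OCC/C=C(\C)CC/C=C(\C)CCC=C(C)C
F2 | step 3 | (−)-ambrox | C1C[C@H]2[C@](C)(O1)CC[C@H]3C(C)(C)CCC[C@@]32C
F3 | step 3 | (+)-sclareolide | O=C1C[C@H]2[C@](C)(O1)CC[C@H]3C(C)(C)CCC[C@@]32C
F4 | step 3 | sclareolide lactol (anomeric mixture) | OC1C[C@H]2[C@](C)(O1)CC[C@H]3C(C)(C)CCC[C@@]32C
F5 | step 3 | (12Z)-13-chloro-14,15-dinorlabd-12-en-8α-ol | Cl/C(C)=C\C[C@H]1[C@](C)(O)CC[C@H]2C(C)(C)CCC[C@@]21C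
F6 | step 6 | (12Z)-13-chloro-7,8α-bis(triethylsilyloxy)-14,15-dinorlabda-6,12-diene | Cl/C(C)=C\C[C@H]1[C@](C)(O[Si](CC)(CC)CC)C(O[Si](CC)(CC)CC)=C[C@H]2C(C)(C)CCC[C@@]21C
F7 | step 6 | (12Z)-13-chloro-7β,8α-bis(triethylsilyloxy)-14,15-dinorlabd-12-en-6α-ol | Cl/C(C)=C\C[C@H]1[C@](C)(O[Si](CC)(CC)CC)[C@@H](O[Si](CC)(CC)CC)[C@H](O)[C@H]2C(C)(C)CCC[C@@]21C
F8 | step 6 | (12Z)-13-chloro-7β,8α-bis(triethylsilyloxy)-14,15-dinorlabd-12-en-6α-yl acetate | Cl/C(C)=C\C[C@H]1[C@](C)(O[Si](CC)(CC)CC)[C@@H](O[Si](CC)(CC)CC)[C@H](OC(C)=O)[C@H]2C(C)(C)CCC[C@@]21C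
F9 | step 6 | (12Z)-7β,8α-bis(triethylsilyloxy)labda-12,14-dien-6α-yl acetate | C=C/C(C)=C\C[C@H]1[C@](C)(O[Si](CC)(CC)CC)[C@@H](O[Si](CC)(CC)CC)[C@H](OC(C)=O)[C@H]2C(C)(C)CCC[C@@]21C
F10 | step 8 | (12Z)-labda-12,14-diene-7α,8α-diol | C=C/C(C)=C\C[C@H]1[C@](C)(O)[C@H](O)C[C@H]2C(C)(C)CCC[C@@]21C
F11 | step 8 | (12Z)-8α-hydroxylabda-12,14-dien-7-one | C=C/C(C)=C\C[C@H]1[C@](C)(O)C(=O)C[C@H]2C(C)(C)CCC[C@@]21C
F12 | step 8 | (12Z)-7,8α-bis(trimethylsilyloxy)labda-6,12,14-triene | C=C/C(C)=C\C[C@H]1[C@](C)(O[Si](C)(C)C)C(O[Si](C)(C)C)=C[C@H]2C(C)(C)CCC[C@@]21C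
F13 | step 8 | (12Z)-6α,8α-bis(trimethylsilyloxy)labda-12,14-dien-7-one | C=C/C(C)=C\C[C@H]1[C@](C)(O[Si](C)(C)C)C(=O)[C@H](O[Si](C)(C)C)[C@H]2C(C)(C)CCC[C@@]21C
F14 | step 8 | (12Z)-6α,8α-dihydroxylabda-12,14-dien-7-one | C=C/C(C)=C\C[C@H]1[C@](C)(O)C(=O)[C@H](O)[C@H]2C(C)(C)CCC[C@@]21C
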